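**The count.** There are 5 questions, and I answer them with two times: how long target lasts, and how long it has been in the flask.

| flask | starting material | other conformer | remark | time |
|---|---|---|---|---|
| ash | 0.10 M | 0.010 M | run made earlier |  |
| oak | 0.050 M | 0.010 M | run made earlier |  |
| south | 0.10 M (fed, over 12.0 h) | 0.0100 M | all but starting material at the start; starting material goes in evenly over 12.0 h, the run ends at 15 h | 15 h |
| north-west | 0.10 M | 0.0100 M | a single well-mixed tank run continuously and read at steady state, 15 h in it on average |  |
| south-east | 0.10 M | 0.0100 M (fed, over 12.0 h) | all but other conformer at the start; other conformer goes in evenly over 12.0 h, the run ends at 15 h | 15 h |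
| south-west | 0.10 M | 0.0100 M | everything together in a closed stirred flask, run for 15 h | 15 h |

| run | time / h | target / % | isomer of the product / % |
|---|---|---|---|
| ash | 0.667 | 3.9 | 0.6 |
| ash | 1.00 | 4.1 | 1.9 |
| ash | 1.50 | 5.8 | 1.0 |
| ash | 2.50 | 7.4 | 3.2 |
| ash | 4.00 | 9.9 | 3.7 |
| ash | 6.00 | 14.7 | 6.6 |
| ash | 10.0 | 18.3 | 8.1 |
| oak | 0.417 | 1.1 | 1.7 |
| oak | 0.833 | 2.8 | 3.2 |
| oak | 1.33 | 3.8 | 1.2 |
| oak | 1.50 | 4.1 | 1.8 |
| oak | 2.00 | 5.2 | 5.2 |
| oak | 2.50 | 9.3 | 2.1 |
| oak | 3.00 | 10.3 | 6.1 |

(standard deviation of a reading: 1 percentage point)

- the stated concentrations are those of everything mixed, before any reaction; amounts are the same in each set-up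
- the feed brings no volume worth counting
- the earlier runs were made in a closed, stirred flask

- the set-up with the highest share of target in all that became target or isomer of the product or over-reaction product, at the outlet or at the end ("none" if the first two lie within 2 percentage points) (south / north-west / south-east / south-west / none)
- share of target in all that became target or isomer of the product or over-reaction product, at the outlet or at the end, south
- share of target in all that became target or isomer of the product or over-reaction product, at the outlet or at the end, north-west
- share of target in all that became target or isomer of the product or over-reaction product, at the outlet or at the end, south-east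
- share of target in all that became target or isomer of the product or over-reaction product, at the outlet or at the end, south-west

**Target's lifetime.** In the ash run target climbs 9.9% in the first 4.00 h, then 8.4 percentage points in the next 6.00 h. I read the slowing as a first-order loss, with a rate proportional to target's own concentration. Slowing divided into the mean target level gives a lifetime τ of 13.1 h. This is a rough reading, with a scatter of 1 point on each reading. I leave isomer of the product out of this clock: in ash it reads 0.374 of target at 4.00 h and 0.443 at 10.0 h.

**The ratio.** Let x be the time t over τ. Target made steadily over t then survives as a fraction f, which is one minus e to the power minus x, divided by x. The rest I count as over-reaction product. For south-west x is 1.14 and f is 59.6%. In the north-west tank the fraction is one over one plus x, so 46.7%, lower than south-west. Feeding starting material moves the making later, so I rank south first. Feeding other conformer leaves starting material in place, so I put south-east beside south-west.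

**The result.** The forecast names south, with 47%, 33.6%, 41.3% and 40% for south, north-west, south-east and south-west, and says of the over-reaction “its order is poorly fixed”. The flask gives south, with 54.1%, 40.2%, 46.1% and 46.1% in that order.

    other conformer ⇌ dormant form (K = 73.0, k = 0.200 h⁻¹)
    target ⇌ isomer of the product (K = 0.470, k = 0.0470 h⁻¹)
    starting material ⇌ other conformer (K = 0.0840, k = 0.0340 h⁻¹)
    other conformer → isomer of the product (k = 0.190 h⁻¹)
    starting material → target (k = 0.0370 h⁻¹)
    target → over-reaction product (k = 0.0660 h⁻¹)

**Using f.** In south-west at 15.0 h, target over target plus over-reaction product is 59.7%, against f of 59.6%. A reading of south-west at 4.0 h has x of 0.305 and f of 86.2%, and there the same ratio is 87.5%. Removing the loss of target to over-reaction product narrows the gap in share of target between north-west and south from 14 points to 3 points.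

(The runs are simulated with made-up constants.)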